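The target of this flask stands one reversible step from the starting material, and the meeting asked how much of it would be there at 1.5 h.

    starting material ⇌ dormant form (K1 = 0.84, k1 = 0.029 s⁻¹)
    isomer of the product B ⇌ starting material (k2 = 0.012 s⁻¹)
    starting material ⇌ target (K3 = 0.17, k3 = 0.012 s⁻¹)
    target ⇌ isomer of the product A (K4 = 0.61, k4 = 0.0041 s⁻¹)
    starting material + protic impurity → quenched substrate (k5 = 1.3 M⁻¹ s⁻¹)
    isomer of the product A ⇌ isomer of the product B (K6 = 25, k6 = 7.2 × 10⁻⁴ s⁻¹)

starting material 0.058 M; protic impurity 5.80 mM; time 1.5 h

* which holds at 1.5 h: what has brought the reaction to rest, or that it has not come to rest (forward and back rates have come level / all of the starting material has reacted / it is still moving)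
* share of the starting material used up at 1.5 h
* target at 1.5 h, in percent of the starting material charged
* isomer of the product B at 1.5 h, in percent of the starting material charged
* amount of target if the flask were left three thousand times as long, in percent of the starting material charged

- what has gone from starting material into another species counts as reacted, even if it can come back
- the reaction counts as stopped when no species that holds the starting material changes by six tenths of a point or more over the second half of the time
- run time (flask): 1.5 h

**Minutes.** The chair asked whether this flask could be reckoned by hand before any run.

I argued that the reversible steps form a ladder on the starting material, and that logarithms turn climbing it into addition. With the starting material as rung zero, in powers of ten, the dormant form stands at −0.0757, the target at −0.770, the isomer of the product A at −0.984 and the isomer of the product B at 0.414. Step 2 carries the inverse of the product of the other three constants, so the ring closes without conflict.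

Undoing the logarithms and adding the rungs gives a sum of 4.71, whose logarithm is 0.673. I proposed to carry one quantity, the target's pool share, meaning the fraction of the unquenched material that stands as target once every reversible step is level: 3.61%, or −1.44 in powers of ten.

I then turned to the irreversible step in this flask, where the protic impurity is the limiting reagent. The ratio c(protic impurity)/c(starting material) takes 10.0% of the charge out, which leaves a pool of 90.0%. With the starting material at its pool level, the impurity's half-life is 0.801 min, shorter than the run. The half-life of the isomer of the product A by step 6, forward rate only, is 0.267 h, also shorter than the run.

So I expected thermodynamic control and committed to this: forward and back rates have come level, conversion 80.9%, target 3.25%, isomer of the product B 49.6%, and target after the long wait 3.25%.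

The maker of the forecast reported forward and back rates have come level, with conversion 80.9%, target 3.25%, isomer of the product B 49.6% and 3.25% of target after the long wait, holding that “the slowest relaxation among the other species takes only a few minutes”.

**Result.** This flask gave forward and back rates have come level, with conversion 80.9%, target 3.25%, isomer of the product B 49.6% and 3.25% of target after the long wait. With the other amounts and the time held, the isomer of the product B moved by 5 points once the protic impurity reached 11.1 mM. The neighbour flask holds 0.023 M of protic impurity, which leaves a pool of 60.3%. Multiplied by the pool share, that pool gives 2.18% of target, and the neighbour flask read 2.18% at 1.50 h.

Its constants were chosen freely, and the outcome is calculated.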